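The constants come from no measurement; no experiment stands behind them.

The tempting mistake here is to give target its bare lifetime and take the catalyst's speed from the charge alone, when target partly sits as idle adduct and each catalyst turn is a chain of waits.

    target → over-reaction product (k1 = 1.0 s⁻¹)
    partner + target ⇌ idle adduct, settled at all times (K2 = 390 M⁻¹)
    partner + catalyst intermediate A → catalyst intermediate B (k3 = 3100 M⁻¹ s⁻¹)
    catalyst intermediate B → free catalyst + target (k4 = 4.6 s⁻¹)
    starting material + free catalyst → catalyst intermediate A (k5 = 1700 M⁻¹ s⁻¹)

| flask | starting material | partner | free catalyst | time | remark |
|---|---|---|---|---|---|
| south-west | 2.0 mM | 1.20 equiv (fed, over 4.0 s) | 10 mol% | 6.0 s | all else is in the flask from the start; the feed brings no volume worth counting |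
| east | 2.0 mM | 1.20 equiv | 10 mol% | 6.0 s | everything together at the start |
| north | 2.0 mM | 1.20 equiv (in portions, 5, over 4.0 s) | 10 mol% | 6.0 s | first portion at the start, last at 4.0 s |
| south-east | 2.0 mM (fed, over 4.0 s) | 1.20 equiv | 10 mol% | 6.0 s | all else is in the flask from the start; the feed brings no volume worth counting |

1. the flask that comes out highest in amount of over-reaction product, in percent of the starting material charged, or "all alike" when all lie within 1.5 percentage points (south-west / east / north / south-east / all alike)
2. over-reaction product at the end, in percent of the starting material charged, south-west
3. over-reaction product at the end, in percent of the starting material charged, east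
4. over-reaction product at the end, in percent of the starting material charged, north
5. over-reaction product at the end, in percent of the starting material charged, south-east

- for target the idle adduct is counted in
- run time (south-west): 6.0 s

I reckon east first, at the point where a fraction 0.7 of the starting material is left, so that [starting material] is 1.40 mM and [partner] is 1.80 mM. Free catalyst waits 0.420 s for starting material, catalyst intermediate A waits 0.179 s for partner, and catalyst intermediate B waits 0.217 s to release target. These add up to the cycle time, the mean time of one catalyst turn, 0.817 s. With the adduct balance taken as settled, target with its adduct decays pseudo-first-order with a lifetime of 1.70 s, and the product trails the turnover by that time. A steady turnover of 0.122 s⁻¹ of the charge then gives 52.6 % in east.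

The weak link is the constant cycle time, since the waits for starting material and for partner lengthen as these reagents fall, though the wait of catalyst intermediate B does not. Summing the waits over the falling concentrations, using up a fraction 0.7 of the starting material takes 6.47 s, which is longer than the 5.72 s of the steady reckoning. The mean turnover therefore drops to 0.108 s⁻¹, and I commit to 46.5 % for east.

A feed or portions hold a reagent back by 2.00 s on average, and I charge each flask the share of the cycle spent waiting for that reagent: 0.439 s for south-west and north, 1.03 s for south-east. That gives 41.7 % for south-west, 41.7 % for north and 35.3 % for south-east, so the highest is east.

The forecast names east, with 43 % for south-west, 51 % for east, 45 % for north and 34 % for south-east, favouring “the flask that starts turning over soonest”.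

The simulation gives east as highest, with 40.8 % for south-west, 50.5 % for east, 41.7 % for north and 33.9 % for south-east.

My cycle time spends 51.4 % of a turn waiting for starting material, and in south-east at 3.48 s free catalyst has a half-life of 0.34 s, longer than the 0.12 s of catalyst intermediate A. Free catalyst is the resting state there, standing at 57.0 % at 6.00 s, more than either intermediate. For the south-east neighbour with 0.80 mM of starting material, the concentration waits stretch and the cycle time becomes 1.72 s, which gives 18.0 %. The simulation gives 18.3 %.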